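**Plan**
- Retrosynthesis: remove the two acetates, cut C13=C14 back to a C13 methyl ketone, trace the C7=C8/C17–OH unit to a 7-ethoxy-17-aldehyde, then cut C9–C10 and C7–C8 of ring B in one operation.
- Enabling feature: ring B is a cyclohexene whose quaternary C10 is bonded to C9 (which carries C11), while C8 carries the oxygenated C17 and sits next to C7. This is the ortho, endo pattern of a [4+2] adduct between a ring A dienyl ether (C7=C6–C5=C10, oxygen on C7) and an (E)-enal (O=C17–C8=C9–C11).
- Forward: ring A is bought as 2,2,6-trimethylcyclohexanone and converted into the dienyl ether (enol triflate, Suzuki coupling). The enal carrying C11–C13 and C16 (C13 as dioxolane) comes from hex-5-en-2-one by ketalisation and cross-metathesis. The cycloaddition closes ring B.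
- Completion: hydrogenate C5=C6, eliminate ethanol to the C7=C8 enal, reduce C17, unmask C13, add C14–C15 by Horner–Wadsworth–Emmons olefination and (i-Bu)2AlH reduction, acetylate both alcohols.
- Stereochemistry: C9 from catalyst-controlled face selection on the enal, C10 from the endo transition state, C5 from hydrogen delivery opposite the C10 methyl, 13E from the olefination. The C7 and C8 centres are temporary.

Key step: step 5

Convention: labdane numbering; β is the face of the C10 methyl (C20), α the opposite face. The target is (5S,9R,10S), i.e. the normal labdane series (5α-H, 9α-H, 10β-CH3).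

Assumption: the (S)-configured cationic oxazaborolidine is taken to leave the C9 Si face (C8 Re face) of the boron-bound s-trans enal open, as the B–O/formyl C–H···O binding model predicts; the (R)-catalyst would be used if the sense proved opposite.

**Route**

Step 1
Reactants: 1 2,2,6-trimethylcyclohexan-1-one
Product: 3 enol triflate 2,6,6-trimethylcyclohex-1-en-1-yl trifluoromethanesulfonate, via lithium enolate 2 (not isolated)
Conditions: LiN(i-Pr)2, THF, −78 → 0 °C; then PhNTf2, 0 °C → rt
Reagents that add atoms: N-phenylbis(trifluoromethanesulfonimide), O=S(=O)(N(c1ccccc1)S(=O)(=O)C(F)(F)F)C(F)(F)F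
Why: enolate O-sulfonylation; the ketone has a single α-hydrogen, so only the tetrasubstituted enolate can form and it is trapped on oxygen as the alkenyl triflate.

Step 2
Reactants: 3 2,6,6-trimethylcyclohex-1-en-1-yl trifluoromethanesulfonate; 4 (E)-2-(2-ethoxyvinyl)-4,4,5,5-tetramethyl-1,3,2-dioxaborolane
Product: 5 (E)-1-(2-ethoxyvinyl)-2,6,6-trimethylcyclohex-1-ene
Conditions: Pd(OAc)2 (5 mol%), SPhos (10 mol%), K3PO4, THF/H2O, 60 °C; chromatography on basic alumina
Reagents that add atoms: none
Why: Suzuki–Miyaura coupling of an alkenyl triflate with an alkenylboronate, in which the bulky biarylphosphine should allow coupling at the hindered tetrasubstituted carbon and the E geometry of the boronate is transferred with retention.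

Step 3
Reactants: 6 hex-5-en-2-one
Product: 7 2-(but-3-en-1-yl)-2-methyl-1,3-dioxolane
Conditions: HOCH2CH2OH, p-TsOH·H2O (cat.), toluene, reflux, Dean–Stark
Reagents that add atoms: ethylene glycol, OCCO
Why: acid-catalysed ketalisation driven by azeotropic removal of water.

Step 4
Reactants: 7 2-(but-3-en-1-yl)-2-methyl-1,3-dioxolane; 8 (E)-but-2-enal
Product: 9 (E)-5-(2-methyl-1,3-dioxolan-2-yl)pent-2-enal
Conditions: second-generation Hoveyda–Grubbs catalyst RuCl2(H2IMes)(=CH-C6H4-2-O-i-Pr) (2 mol%), 8 (4 equiv), CH2Cl2, 40 °C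
Reagents that add atoms: none
Why: olefin cross-metathesis of a terminal alkene with an enal, which releases propene and should give the conjugated (E)-enal as the thermodynamically preferred isomer.

Step 5
Reactants: 5 (E)-1-(2-ethoxyvinyl)-2,6,6-trimethylcyclohex-1-ene (1.5 equiv); 9 (E)-5-(2-methyl-1,3-dioxolan-2-yl)pent-2-enal
Product: 10 7α-ethoxy-13,13-(ethylenedioxy)-14,15-dinorlabd-5-en-17-al (8α-CHO, 9α-H, 10β-CH3)
Conditions: (S)-3,3-diphenyl-1-(o-tolyl)tetrahydro-1H,3H-pyrrolo[1,2-c][1,3,2]oxazaborole (20 mol%), Tf2NH (18 mol%), CH2Cl2, −78 → −40 °C; then Et3N; chromatography on Et3N-deactivated silica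
Reagents that add atoms: none
Why: Proposed new method: the boron-bound s-trans enal 9 should be attacked at C9 by C10, the ethoxy-activated vinylogous terminus of diene 5, while C7 closes onto the enolate carbon C8 in a concerted but strongly asynchronous normal-demand [4+2]; the closest known reactions are cationic-oxazaborolidine-catalysed endo Diels–Alder additions of (E)-β-substituted enals to 1-vinylcycloalkene dienes, and the thermal cycloaddition of 2,6,6-trimethyl-1-vinylcyclohexene with acetylenedicarboxylate, which shows that this twisted diene can form the quaternary C10 bond. Ring B closes as the six-membered ring of an intermolecular [4+2] cycloaddition, C9–C10 and C7–C8 being formed suprafacially on both partners. C9 and the transient C8 are set by the catalyst, whose cis phenyl group is expected to cover the C9 Re face so that the diene adds to the Si face; C10 follows from endo approach of the formyl group, which places the C11 chain cis to the C10 methyl; C7 follows from the E geometry of the enol ether and the C8/C9 trans relationship from the E geometry of the enal. The step needs ortho regiochemistry, secured by the ethoxy donor on C7, endo selectivity, favoured by Lewis-acid activation of the (E)-enal, and enantiofacial selectivity, supplied by the catalyst.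

Step 6
Reactants: 10 7α-ethoxy-13,13-(ethylenedioxy)-14,15-dinorlabd-5-en-17-al
Product: 11 7α-ethoxy-13,13-(ethylenedioxy)-14,15-dinor-5α-labdan-17-al
Conditions: H2 (3 atm), 10% Pd/C, EtOAc, rt
Reagents that add atoms: none
Why: heterogeneous catalytic hydrogenation in which the β face of C5=C6 is covered by the axial C10 methyl and the β methyl on C4, so hydrogen should add from the α face and give the 5α-H trans ring fusion, as is usual for Δ5 octalins with an angular methyl group, while aldehyde, ether and ketal are inert in neutral EtOAc.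

Step 7
Reactants: 11 7α-ethoxy-13,13-(ethylenedioxy)-14,15-dinor-5α-labdan-17-al
Product: 12 13,13-(ethylenedioxy)-14,15-dinorlabd-7-en-17-al
Conditions: DBU (1.5 equiv), CH2Cl2, rt
Reagents that add atoms: none
Why: E1cB β-elimination of ethanol from a β-alkoxy aldehyde, with the axial C8–H anti to the axial C7–OEt; C9–H is not conjugated to the carbonyl, so C9 should keep its configuration.

Step 8
Reactants: 12 13,13-(ethylenedioxy)-14,15-dinorlabd-7-en-17-al
Product: 13 13,13-(ethylenedioxy)-14,15-dinorlabd-7-en-17-ol
Conditions: NaBH4, CeCl3·7H2O, MeOH, 0 °C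
Reagents that add atoms: none
Why: Luche reduction, which delivers hydride selectively to the carbonyl carbon of the enal and leaves the ketal untouched.

Step 9
Reactants: 13 13,13-(ethylenedioxy)-14,15-dinorlabd-7-en-17-ol
Product: 14 17-hydroxy-14,15-dinorlabd-7-en-13-one
Conditions: 1 M aq. HCl, THF, rt
Reagents that add atoms: water, O
Why: acid hydrolysis of a ketone dioxolane under conditions dilute enough to leave the primary allylic alcohol unchanged.

Step 10
Reactants: 14 17-hydroxy-14,15-dinorlabd-7-en-13-one; 15 triethyl phosphonoacetate (3 equiv)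
Product: 17 ethyl (13E)-17-hydroxylabda-7,13-dien-15-oate, via sodium phosphonate 16 (not isolated)
Conditions: NaH (2.8 equiv), THF, 0 °C; then 14, rt → 50 °C; chromatographic removal of the minor 13Z isomer
Reagents that add atoms: none
Why: Horner–Wadsworth–Emmons olefination of a methyl ketone, in which the stabilised phosphonate carbanion is too weakly basic to deprotonate the free C17 hydroxyl and reversible addition should favour the E isomer with the C12 chain trans to the ester.

Step 11
Reactants: 17 ethyl (13E)-17-hydroxylabda-7,13-dien-15-oate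
Product: 18 (13E)-labda-7,13-diene-15,17-diol
Conditions: (i-Bu)2AlH (4.5 equiv), CH2Cl2, −78 → 0 °C; aq. KNaC4H4O6 (potassium sodium tartrate)
Reagents that add atoms: none
Why: 1,2-reduction of an α,β-unsaturated ester to the allylic alcohol by the aluminium hydride, which leaves the alkene geometry intact.

Step 12
Reactants: 18 (13E)-labda-7,13-diene-15,17-diol
Product: 19 (13E)-labda-7,13-diene-15,17-diyl diacetate
Conditions: Ac2O, pyridine, DMAP (cat.), CH2Cl2, rt
Reagents that add atoms: acetic anhydride, CC(=O)OC(C)=O
Why: DMAP-catalysed acylation of both unhindered primary allylic alcohols.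

**Compound list**

1 | 2,2,6-trimethylcyclohexan-1-one (racemic; its stereocentre is lost in step 1) | CC1CCCC(C)(C)C1=O | starting material
2 | lithium 2,6,6-trimethylcyclohex-1-en-1-olate | [Li]OC1=C(C)CCCC1(C)C | intermediate (not isolated)
3 | 2,6,6-trimethylcyclohex-1-en-1-yl trifluoromethanesulfonate | CC1=C(OS(=O)(=O)C(F)(F)F)C(C)(C)CCC1 | intermediate
4 | (E)-2-(2-ethoxyvinyl)-4,4,5,5-tetramethyl-1,3,2-dioxaborolane | CCO/C=C/B1OC(C)(C)C(C)(C)O1 | starting material
5 | (E)-1-(2-ethoxyvinyl)-2,6,6-trimethylcyclohex-1-ene | CCO/C=C/C1=C(C)CCCC1(C)C | intermediate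
6 | hex-5-en-2-one | CC(=O)CCC=C | starting material
7 | 2-(but-3-en-1-yl)-2-methyl-1,3-dioxolane | CC1(CCC=C)OCCO1 | intermediate
8 | (E)-but-2-enal | C/C=C/C=O | starting material
9 | (E)-5-(2-methyl-1,3-dioxolan-2-yl)pent-2-enal | CC1(OCCO1)CC/C=C/C=O | intermediate
10 | 7α-ethoxy-13,13-(ethylenedioxy)-14,15-dinorlabd-5-en-17-al (8α-CHO, 9α-H, 10β-CH3) | CC1(OCCO1)CC[C@H]1[C@H](C=O)[C@H](OCC)C=C2C(C)(C)CCC[C@]12C | intermediate
11 | 7α-ethoxy-13,13-(ethylenedioxy)-14,15-dinor-5α-labdan-17-al (8α-CHO, 9α-H) | CC1(OCCO1)CC[C@H]1[C@H](C=O)[C@H](OCC)C[C@H]2C(C)(C)CCC[C@]12C | intermediate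
12 | 13,13-(ethylenedioxy)-14,15-dinorlabd-7-en-17-al | CC1(OCCO1)CC[C@H]1C(C=O)=CC[C@H]2C(C)(C)CCC[C@]12C | intermediate
13 | 13,13-(ethylenedioxy)-14,15-dinorlabd-7-en-17-ol | CC1(OCCO1)CC[C@H]1C(CO)=CC[C@H]2C(C)(C)CCC[C@]12C | intermediate
14 | 17-hydroxy-14,15-dinorlabd-7-en-13-one | CC(=O)CC[C@H]1C(CO)=CC[C@H]2C(C)(C)CCC[C@]12C | intermediate
15 | triethyl phosphonoacetate | CCOC(=O)CP(=O)(OCC)OCC | starting material
16 | sodium salt of triethyl phosphonoacetate | [Na+].CCOC(=O)[CH-]P(=O)(OCC)OCC | intermediate (not isolated)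
17 | ethyl (13E)-17-hydroxylabda-7,13-dien-15-oate | CCOC(=O)/C=C(\C)CC[C@H]1C(CO)=CC[C@H]2C(C)(C)CCC[C@]12C | intermediate
18 | (13E)-labda-7,13-diene-15,17-diol | OC/C=C(\C)CC[C@H]1C(CO)=CC[C@H]2C(C)(C)CCC[C@]12C | intermediate
19 | (5S,9R,10S,13E)-labda-7,13-diene-15,17-diyl diacetate | CC(=O)OC/C=C(\C)CC[C@H]1C(COC(C)=O)=CC[C@H]2C(C)(C)CCC[C@]12C | target

**Step count and risks**

Total step count: 12. Longest linear sequence: 10 (steps 1, 2, 5–12; the enal branch, steps 3, 4, 5–12, is equally long).

Steps most likely to fail: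

1. Step 5. Bond formation at the tetrasubstituted terminus C10 of the twisted dienyl ether may be too slow. The enol ether could then react through C6 to give open-chain Michael or carbonyl adducts, or be protonated by the acid catalyst, or the ketal could be ionised; endo and face selectivity may also be incomplete. The fallback is a chiral-pool relay that uses only known reactions. It sets out from no numbered compound: 1 to 12 are bypassed, and carbons C1–C13 with C5, C9 and C10 already correct are taken from commercial (+)-manool F1. It comes back to the route at 13. Oxidative cleavage of the tertiary vinyl carbinol of F1 (KMnO4, MgSO4, acetone, 0 °C) should give 14,15-dinorlabd-8(17)-en-13-one F2. Mild ketalisation (ethylene glycol, PPTS, benzene, reflux) should give 13,13-(ethylenedioxy)-14,15-dinorlabd-8(17)-ene F3. Epoxidation of the exocyclic alkene (mCPBA, NaHCO3, CH2Cl2, 0 °C) should give mainly 8α,17-epoxy-13,13-(ethylenedioxy)-14,15-dinorlabdane F4; either C8 epimer serves. Isomerisation of the epoxide to the allylic alcohol with loss of a C7 hydrogen (Al(O-i-Pr)3, toluene, reflux) should then give 13, from which steps 9–12 follow unchanged.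

2. Step 6. Hydrogenation of the hindered trisubstituted alkene may be slow, which would let hydrogenolysis of the allylic C7–O bond or addition from the β face compete. The fallback sets out from 10 and comes back at 11; it moves the hydrogenation to the alcohol oxidation level and makes it directed. Reduction of 10 (NaBH4, MeOH, 0 °C) should give 7α-ethoxy-13,13-(ethylenedioxy)-14,15-dinorlabd-5-en-17-ol F5. Homogeneous hydrogenation with [Ir(cod)(PCy3)(py)]PF6 (H2 1 atm, CH2Cl2, rt) should be directed by the α-oriented hydroxyl and ether oxygens to the α face and give 7α-ethoxy-13,13-(ethylenedioxy)-14,15-dinor-5α-labdan-17-ol F6. Oxidation with Dess–Martin periodinane (NaHCO3, CH2Cl2) returns 11.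

3. Step 10. The olefination of the methyl ketone may be sluggish and give incomplete E selectivity, with the geometric isomers hard to separate. The fallback sets out from 14 and comes back at 18; it fixes the geometry by syn carbometalation of an alkyne. Silylation (TBSCl, imidazole, DMF) should give 17-(tert-butyldimethylsilyloxy)-14,15-dinorlabd-7-en-13-one F7. Kinetic enolisation at the methyl group and phosphorylation (LiN(i-Pr)2, THF, −78 °C; ClP(O)(OEt)2) should give the enol phosphate diethyl 17-(tert-butyldimethylsilyloxy)-14,15-dinorlabda-7,13(16)-dien-13-yl phosphate F8. Elimination (LiN(i-Pr)2, 2.2 equiv, −78 °C → rt) should give the terminal alkyne 17-(tert-butyldimethylsilyloxy)-14,15-dinorlabd-7-en-13(16)-yne F9. Zirconium-catalysed methylalumination (Me3Al, Cp2ZrCl2, CH2Cl2, rt; then n-BuLi, (CH2O)n, THF) should give (13E)-17-(tert-butyldimethylsilyloxy)labda-7,13-dien-15-ol F10. Desilylation (Bu4NF, THF) returns 18.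

**Further compounds**

F1 | step 5 | (+)-manool, (13R)-labda-8(17),14-dien-13-ol | C=C[C@](C)(O)CC[C@H]1C(=C)CC[C@H]2C(C)(C)CCC[C@]12C
F2 | step 5 | 14,15-dinorlabd-8(17)-en-13-one | CC(=O)CC[C@H]1C(=C)CC[C@H]2C(C)(C)CCC[C@]12C
F3 | step 5 | 13,13-(ethylenedioxy)-14,15-dinorlabd-8(17)-ene | CC1(OCCO1)CC[C@H]1C(=C)CC[C@H]2C(C)(C)CCC[C@]12C
F4 | step 5 | 8α,17-epoxy-13,13-(ethylenedioxy)-14,15-dinorlabdane | CC1(OCCO1)CC[C@H]1[C@@]3(CO3)CC[C@H]2C(C)(C)CCC[C@]12C
F5 | step 6 | 7α-ethoxy-13,13-(ethylenedioxy)-14,15-dinorlabd-5-en-17-ol | CC1(OCCO1)CC[C@H]1[C@H](CO)[C@H](OCC)C=C2C(C)(C)CCC[C@]12C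
F6 | step 6 | 7α-ethoxy-13,13-(ethylenedioxy)-14,15-dinor-5α-labdan-17-ol | CC1(OCCO1)CC[C@H]1[C@H](CO)[C@H](OCC)C[C@H]2C(C)(C)CCC[C@]12C
F7 | step 10 | 17-(tert-butyldimethylsilyloxy)-14,15-dinorlabd-7-en-13-one | CC(=O)CC[C@H]1C(CO[Si](C)(C)C(C)(C)C)=CC[C@H]2C(C)(C)CCC[C@]12C
F8 | step 10 | diethyl 17-(tert-butyldimethylsilyloxy)-14,15-dinorlabda-7,13(16)-dien-13-yl phosphate | C=C(OP(=O)(OCC)OCC)CC[C@H]1C(CO[Si](C)(C)C(C)(C)C)=CC[C@H]2C(C)(C)CCC[C@]12C
F9 | step 10 | 17-(tert-butyldimethylsilyloxy)-14,15-dinorlabd-7-en-13(16)-yne | C#CCC[C@H]1C(CO[Si](C)(C)C(C)(C)C)=CC[C@H]2C(C)(C)CCC[C@]12C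
F10 | step 10 | (13E)-17-(tert-butyldimethylsilyloxy)labda-7,13-dien-15-ol | OC/C=C(\C)CC[C@H]1C(CO[Si](C)(C)C(C)(C)C)=CC[C@H]2C(C)(C)CCC[C@]12C
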